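**Assumption:** the target has no stereocentre, stereoaxis or C=C geometry, so it is achiral and needs no enantiocontrol. (E)-Hept-3-en-2-one is bought as the commercial flavour chemical.

## Retrosynthetic overview
1. Target 14 comes from double hydrogenolysis of the O-benzyl ether and benzyl ester in 13. The depside C(=O)–O bond of 13 is cut into A-ring acid 9 and B-ring phenol 11.
2. Both 9 and 11 derive from one building block, methyl divarate 6. The A branch is 4-O-Bn, 2-O-Me, then saponification. The B branch is saponification, then benzyl ester formation.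
3. Compound 6 comes from oxidative aromatisation of the cyclohexane-1,3-dione ester 4.
4. The key C–C bond is an intermolecular Michael addition of dimethyl malonate 2 to (E)-hept-3-en-2-one 1. A Dieckmann/Claisen closure follows in the same pot.
5. Ring order: the carbocycle is built once (step 1), aromatised (step 2), then split to serve as both ring A and ring B.

## Route

**Step 1**
Reactants: 1 (E)-hept-3-en-2-one; 2 dimethyl malonate
Product: 4 methyl 2-hydroxy-4-oxo-6-propylcyclohex-2-ene-1-carboxylate (racemic), via Michael adduct dimethyl 2-(2-oxoheptan-4-yl)malonate 3 (not isolated)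
Conditions: NaOMe (1.1 equiv), MeOH, rt then reflux 4 h; evaporate, take up in water, wash with CH2Cl2, then cold 2 M HCl to pH 3
Reagents that add atoms: none
Why: The malonate anion adds 1,4 to the enone (Michael addition) and the methyl-ketone enolate of 3 closes onto one ester (Dieckmann/Claisen condensation), driven by formation of the stable dione enolate; the two racemic stereocentres do not matter because step 2 destroys them.

**Step 2**
Reactants: 4 methyl 2-hydroxy-4-oxo-6-propylcyclohex-2-ene-1-carboxylate
Product: 6 methyl 2,4-dihydroxy-6-propylbenzoate (methyl divarate), via 3-bromo enol-dione ester 5 (not isolated)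
Conditions: Br2 (1.0 equiv), DMF, 0 °C, 1 h; then 80 °C, 12 h
Reagents that add atoms: bromine, BrBr (its Br is carried only by intermediate 5 and is lost again before 6)
Why: α-Bromination of the enolised 1,3-dione uses up the Br2 at 0 °C before any electron-rich arene exists, and heating then causes dehydrobromination and tautomerisation (oxidative aromatisation) to the resorcylate.

**Step 3**
Reactants: 6 methyl 2,4-dihydroxy-6-propylbenzoate
Product: 7 methyl 4-(benzyloxy)-2-hydroxy-6-propylbenzoate
Conditions: BnBr (1.05 equiv), K2CO3 (1.2 equiv), acetone, reflux, 8 h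
Reagents that add atoms: benzyl bromide, BrCc1ccccc1
Why: In this Williamson ether synthesis the free, more acidic 4-OH reacts selectively, because the 2-OH is held in a hydrogen bond to the ester carbonyl.

**Step 4**
Reactants: 7 methyl 4-(benzyloxy)-2-hydroxy-6-propylbenzoate
Product: 8 methyl 4-(benzyloxy)-2-methoxy-6-propylbenzoate
Conditions: MeI (3 equiv), K2CO3 (3 equiv), DMF, 45 °C, 16 h
Reagents that add atoms: methyl iodide, CI
Why: Excess MeI and base in a dipolar aprotic solvent force Williamson O-methylation of the only remaining (chelated) phenol.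

**Step 5**
Reactants: 8 methyl 4-(benzyloxy)-2-methoxy-6-propylbenzoate
Product: 9 4-(benzyloxy)-2-methoxy-6-propylbenzoic acid
Conditions: KOH (10 equiv), DMSO–H2O 4:1, 100 °C, 16 h; then cold 1 M HCl
Reagents that add atoms: potassium hydroxide, [K+].[OH-] (supplies the new carboxyl oxygen)
Why: Poorly solvated hydroxide in aqueous DMSO saponifies the 2,6-disubstituted benzoate (BAc2 hydrolysis), while both aryl ethers are inert to base.

**Step 6**
Reactants: 6 methyl 2,4-dihydroxy-6-propylbenzoate
Product: 10 2,4-dihydroxy-6-propylbenzoic acid (divaric acid)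
Conditions: 2.5 M aq KOH (10 equiv), MeOH, N2, reflux, 12 h; then 1 M HCl at 0 °C to pH 2–3, extract with EtOAc, concentrate below 30 °C
Reagents that add atoms: potassium hydroxide, [K+].[OH-] (supplies the new carboxyl oxygen)
Why: Saponification proceeds through the base-stable polyanion, and cold acidification with no heating avoids protodecarboxylation of the free resorcylic acid.

**Step 7**
Reactants: 10 2,4-dihydroxy-6-propylbenzoic acid
Product: 11 benzyl 2,4-dihydroxy-6-propylbenzoate
Conditions: BnBr (1.05 equiv), KHCO3 (1.3 equiv), DMF, rt, 20 h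
Reagents that add atoms: benzyl bromide, BrCc1ccccc1
Why: Bicarbonate deprotonates only the carboxylic acid, so SN2 carboxylate alkylation gives the benzyl ester and leaves both phenols free.

**Step 8**
Reactants: 9 4-(benzyloxy)-2-methoxy-6-propylbenzoic acid; 11 benzyl 2,4-dihydroxy-6-propylbenzoate
Product: 13 benzyl 4-{[4-(benzyloxy)-2-methoxy-6-propylbenzoyl]oxy}-2-hydroxy-6-propylbenzoate, via mixed trifluoroacetic anhydride 12 (not isolated)
Conditions: TFAA (5 equiv), anhydrous toluene, rt, 3 h; aqueous NaHCO3 work-up
Reagents that add atoms: trifluoroacetic anhydride, O=C(OC(=O)C(F)(F)F)C(F)(F)F (its CF3CO group sits only in intermediate 12; nothing from it remains in 13)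
Why: In this mixed-anhydride esterification the electron-rich hindered acid is activated as an acylium-like trifluoroacetyl anhydride, which acylates the unchelated 4-OH of 11 and spares the hydrogen-bonded 2-OH.

**Step 9**
Reactants: 13 benzyl 4-{[4-(benzyloxy)-2-methoxy-6-propylbenzoyl]oxy}-2-hydroxy-6-propylbenzoate
Product: 14 2-hydroxy-4-[(4-hydroxy-2-methoxy-6-propylbenzoyl)oxy]-6-propylbenzoic acid (target)
Conditions: H2 (1 atm), 10% Pd/C, EtOAc, rt, 3 h
Reagents that add atoms: none
Why: Neutral catalytic hydrogenolysis cleaves both benzylic C–O bonds in a non-nucleophilic solvent, so the aryl ester (depside) link and the methyl ether survive.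

## Compound list
1 | (E)-hept-3-en-2-one | CCC/C=C/C(C)=O | starting material
2 | dimethyl malonate | COC(=O)CC(=O)OC | starting material
3 | dimethyl 2-(2-oxoheptan-4-yl)malonate (racemic) | CCCC(CC(C)=O)C(C(=O)OC)C(=O)OC | intermediate (not isolated)
4 | methyl 2-hydroxy-4-oxo-6-propylcyclohex-2-ene-1-carboxylate (enol of the 2,4-dioxo ester; racemic diastereomer mixture) | CCCC1CC(=O)C=C(O)C1C(=O)OC | intermediate
5 | methyl 3-bromo-2-hydroxy-4-oxo-6-propylcyclohex-2-ene-1-carboxylate (racemic) | CCCC1CC(=O)C(Br)=C(O)C1C(=O)OC | intermediate (not isolated)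
6 | methyl 2,4-dihydroxy-6-propylbenzoate | CCCc1cc(O)cc(O)c1C(=O)OC | intermediate
7 | methyl 4-(benzyloxy)-2-hydroxy-6-propylbenzoate | CCCc1cc(OCc2ccccc2)cc(O)c1C(=O)OC | intermediate
8 | methyl 4-(benzyloxy)-2-methoxy-6-propylbenzoate | CCCc1cc(OCc2ccccc2)cc(OC)c1C(=O)OC | intermediate
9 | 4-(benzyloxy)-2-methoxy-6-propylbenzoic acid | CCCc1cc(OCc2ccccc2)cc(OC)c1C(=O)O | intermediate
10 | 2,4-dihydroxy-6-propylbenzoic acid | CCCc1cc(O)cc(O)c1C(=O)O | intermediate
11 | benzyl 2,4-dihydroxy-6-propylbenzoate | CCCc1cc(O)cc(O)c1C(=O)OCc1ccccc1 | intermediate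
12 | 4-(benzyloxy)-2-methoxy-6-propylbenzoic trifluoroacetic anhydride | CCCc1cc(OCc2ccccc2)cc(OC)c1C(=O)OC(=O)C(F)(F)F | intermediate (not isolated)
13 | benzyl 4-{[4-(benzyloxy)-2-methoxy-6-propylbenzoyl]oxy}-2-hydroxy-6-propylbenzoate | CCCc1cc(OC(=O)c2c(CCC)cc(OCc3ccccc3)cc2OC)cc(O)c1C(=O)OCc1ccccc1 | intermediate
14 | 2-hydroxy-4-[(4-hydroxy-2-methoxy-6-propylbenzoyl)oxy]-6-propylbenzoic acid (achiral) | CCCc1cc(OC(=O)c2c(CCC)cc(O)cc2OC)cc(O)c1C(=O)O | target

## Summary
Total step count: 9.
Longest linear sequence: 7 (steps 1, 2, 3, 4, 5, 8, 9). The B-ring branch is steps 6 and 7, starting from 6.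

## Steps most likely to fail

**Step 2 (aromatisation).** The risks are moderate yield, ring over-bromination, and ester loss if the mixture is overheated. The fallback sets out from 4 and comes back at 6. Rather than trying to stop at one oxidation equivalent, 4 is treated with excess Br2 (3.2 equiv) in AcOH at rt. Aromatisation and nuclear bromination then run to a single crystalline end point, methyl 3,5-dibromo-2,4-dihydroxy-6-propylbenzoate F1. Both bromines are removed afterwards by hydrogenolysis (H2, Pd/C, NaOAc, MeOH, rt) to give 6.

**Step 6 (saponification to the decarboxylation-prone acid).** The fallback sets out from 6 and comes back at 10. Both phenols are first masked with BnBr (2.5 equiv) and K2CO3 in DMF at 60 °C, giving methyl 2,4-bis(benzyloxy)-6-propylbenzoate F2. This is saponified under the conditions of step 5 (KOH, DMSO–H2O, 100 °C) to 2,4-bis(benzyloxy)-6-propylbenzoic acid F3, which tolerates acidic work-up far better than the free resorcylic acid. Neutral hydrogenolysis (H2, Pd/C, EtOAc, rt) then releases 10 without acid or heat, and 10 goes straight into step 7.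

**Step 8 (depside coupling of a hindered acid).** The fallback sets out from 9 and comes back at 13. The acid-promoted one-pot activation is replaced by a discrete acyl donor and base-promoted acyl transfer. Acid 9 is converted with (COCl)2 and catalytic DMF in CH2Cl2 (0 °C to rt) into 4-(benzyloxy)-2-methoxy-6-propylbenzoyl chloride F4. After stripping the volatiles, F4 is added to 11 with pyridine and DMAP (0.2 equiv) in CH2Cl2, 0 °C to rt. The more acidic, unchelated 4-OH is acylated through the acylpyridinium ion to give 13.

## Further compounds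
F1 | step 2 | methyl 3,5-dibromo-2,4-dihydroxy-6-propylbenzoate | CCCc1c(Br)c(O)c(Br)c(O)c1C(=O)OC
F2 | step 6 | methyl 2,4-bis(benzyloxy)-6-propylbenzoate | CCCc1cc(OCc2ccccc2)cc(OCc2ccccc2)c1C(=O)OC
F3 | step 6 | 2,4-bis(benzyloxy)-6-propylbenzoic acid | CCCc1cc(OCc2ccccc2)cc(OCc2ccccc2)c1C(=O)O
F4 | step 8 | 4-(benzyloxy)-2-methoxy-6-propylbenzoyl chloride | CCCc1cc(OCc2ccccc2)cc(OC)c1C(=O)Cl
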